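1. The target was the minor of two isomers, and I had to give the share of its partner, isomer of the product over isomer plus target, in a flask charged with 2.0 mM of solid substrate.

| setting | eta | gamma | flask |
|---|---|---|---|
| solid substrate | 1.3 mM | 3 mM | 2.0 mM |
| remark | run made earlier | run made earlier |  |
| time |  |  | 12 min |

- eta (time / min: isomer of the product / %, target / %): 1.00: 71, 5; 2.00: 74, 7; 3.00: 74, 6; 4.00: 75, 6; 5.00: 75, 6; 6.00: 74, 6; 8.00: 74, 7
- gamma (time / min: isomer of the product / %, target / %): 0.417: 10, 0; 1.00: 36, 5; 2.00: 72, 2; 3.00: 73, 5; 4.00: 73, 5; 6.00: 74, 3; 8.00: 72, 3

(scatter of a reading: 1.5 percentage points)

* share of isomer of the product in isomer of the product plus target at 6.0 s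
* share of isomer of the product in isomer of the product plus target at 1.0 min
* share of isomer of the product in isomer of the product plus target at 12 min

- given per volume of solution although it is solid: solid substrate
- the numbers in the tables scatter with a standard deviation of 1.5 percentage points
- at the start none of the solid substrate is in solution

2. I averaged the 9 readings from 3.00 min to 8.00 min in the two earlier runs together, which gave isomer 73.8% and target 5.22%, so 21.0% of the charge stood in neither, more than the target itself, and yet the share looked sharply readable.

3. The two facts fit together, since the share, or selectivity, is a ratio within the pair, so the gap drops out of it. I wrote the share as one minus the leak, the target divided by isomer plus target, and from the means the leak came to 6.61%.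

4. An error in the target moved the share 14.1 times as far as the same error in the isomer, so the target readings carried the reckoning, and 9 of them held its mean to about 0.5 percentage points.

5. I committed to 93.4% at 1.0 min and 12 min, and to the same at 6.0 s with little trust, since the earliest reading of the gamma run, at 0.417 min, showed isomer of just 10%, where one standard deviation of target meant a leak of 13.0%.

6. The forecast, saying “Selectivity appears independent of time”, gave 94%, 93.5% and 93.5%, which stands above my figure by 0.61 points at 6.0 s and by 0.11 points at the two later times; the flask gave 87.2%, 93.2% and 94.3%, so the leak at 6.0 s was twice my plateau value.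

    starting material ⇌ other conformer (K = 1.00, k = 0.127 s⁻¹)
    starting material → target (k = 0.00575 s⁻¹)
    other conformer → isomer of the product (k = 0.231 s⁻¹)
    target ⇌ isomer of the product (K = 26.3, k = 4.71 × 10⁻⁴ s⁻¹)
    solid substrate ⇌ starting material, rate k5*(cs5 - [starting material]) while solid is left; crystals form when [starting material] > cs5 (solubility = 0.970 mM, k = 0.0404 s⁻¹)
    2 starting material → self-condensation product (k = 52.7 M⁻¹ s⁻¹)

The neighbour flask, charged with 0.50 mM of solid substrate, took the same reckoning: my leak of 6.61% on its isomer of 80.7% gave target 5.71%, and it held 4.89%, a leak of 5.71%, against 5.70% in the flask at 12 min. Its share was 94.3%, while its self-condensation product, counted as the two it holds, stood at 14.4% against 20.9% in the flask.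

Readings and results are calculated on assumed constants; scatter was added.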